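Dissolved substrate has a half-life of 0.31 h by step 2 with the partner as charged, far shorter than the 30 h of the run, so what I watch in this flask is the supply from the solid.

    solid substrate ⇌ dissolved substrate, rate k1*(cs1 - [dissolved substrate]) while solid is left; crystals form when [dissolved substrate] > cs1 (cs1 = 7.1 mM, k1 = 0.0599 h⁻¹)
    dissolved substrate + partner → target (k2 = 55.3 L mol⁻¹ h⁻¹)
    dissolved substrate + target → side product (k3 = 44.4 L mol⁻¹ h⁻¹)
    solid substrate + protic impurity → quenched substrate (k4 = 133 L mol⁻¹ h⁻¹)
    partner ⇌ dormant form (K5 = 0.472, k5 = 0.0331 h⁻¹)

solid substrate 20 mM; partner 2.00 equiv; protic impurity 0.400 mM; time 30 h

- percentages count the solid substrate that a species holds: one side product counts as two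
- solid, in amounts per volume of the solution: solid substrate
- at the start none of the solid substrate is in solution
- dissolved substrate means what is dissolved; the solid is not counted in it
- run time (flask): 30 h

- the target standing at 30 h, as a percentage of the solid substrate charged
- concentration of dissolved substrate in solution at 30 h, in percent of saturation

In this flask the solid must in the end dissolve and react away, so I ask how fast that end is approached. With [dissolved substrate] near zero, dissolution runs at its ceiling, coefficient times solubility, 0.425 mM h⁻¹. I carry one quantity, the feed time, the solid substrate charged divided by that ceiling, 47.0 h. It is longer than the run, so I expect solid still standing at the end, with no more than 63.8% of the charge delivered.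

But is the solution really empty? Against the partner as charged, the supply balances at 0.192 mM, far below the solubility, so with the partner as charged dissolution is the rate-limiting step. But the partner does not stay as charged: it relaxes with the dormant form in 6.71 h, well inside the run, and the target competes for dissolved substrate. So I reckon the end of this flask directly. The protic impurity takes 0.400 mM of solid, but the ceiling of the feed does not depend on how much solid stands, so up to 12.8 mM can pass through solution. If each of those took one partner and the dormant form stood at equilibrium, about 18.5 mM of free partner would remain. If the target held that whole amount, [dissolved substrate] would stand near 0.267 mM, or 3.77% of saturation. The net gain of target per substrate fed would fall from 1 to 0.287, and averaging those gives 41.1% of the charge. That average is rough: its end point counts all of 12.8 mM as target.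

The forecast gives 44% and 3.9%, above my target figure, on the grounds that “the growing target takes an increasing share of the dissolved substrate”.

The flask gives 43.7% and 3.88%, with 36.4% of the solid standing where the feed time leaves 36.2%. In the neighbour flask, charged with 8.0 mM of solid substrate at the same equivalents of partner and with 0.0500 equiv of protic impurity, the feed time is 18.8 h, shorter than the run, so the solid there should be gone by the end, and the neighbour flask reads 0% of it. That flask holds target 57.9% and side product 37.0%.

The rate constants stand for no real mixture.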